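The constants are invented; the flask was simulated.

You have a closed, stirred vessel in which solid Z dissolves to J and J takes up G at either of two sites, and a second G turns either mono adduct into G.J.G.

the same everywhere: Z 1.5 M; G 1.58 M; time 12 h

| flask | remark | temperature |
|---|---|---|
| noon | at 90 °C until 4.0 h, from then on at 65 °C |  |
| winter |  | 65 °C |
| autumn |  | 90 °C |

    J + G → X (k1 = 1.92 × 10⁻⁴ L mol⁻¹ s⁻¹, Ea1 = 85.0 kJ mol⁻¹)
    Z ⇌ J, rate k2*(cs2 - [J]) while solid is left; crystals form when [J] > cs2 (cs2 = 1.4 M, k2 = 2.39 × 10⁻⁴ s⁻¹)
    J + G → J.G (k3 = 1.62 × 10⁻⁴ L mol⁻¹ s⁻¹, Ea3 = 88.0 kJ mol⁻¹)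
    G + J.G → G.J.G (k4 = 1.66 × 10⁻⁴ L mol⁻¹ s⁻¹, Ea4 = 86.0 kJ mol⁻¹)
    G + X → G.J.G (k5 = 5.57 × 10⁻⁵ L mol⁻¹ s⁻¹, Ea5 = 92.0 kJ mol⁻¹)
    (constants at 90 °C)

- Z is a solid; its amount is given per volume of the solution
- all constants are for 90 °C and move with temperature by the activation energies
- at the start none of Z is in solution
- what has only dissolved of Z counts as not reacted

1. the best flask by amount of J.G, in percent of the Z charged; "all alike" if 1.5 percentage points covers them all (noon / winter / autumn / all alike)
2. amount of J.G at the end, in percent of the Z charged, noon
3. amount of J.G at the end, in percent of the Z charged, winter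
4. amount of J.G at the end, in percent of the Z charged, autumn

Climb the ladder of times first, counting each as a power of ten against the run of 12 h. At 90 °C and full G, a J lives 0.497 h, a power of −1.38. Dissolving takes 1.16 h, a power of −1.01. At 65 °C a J lives 4.11 h, a power of −0.465. So in the autumn flask the life of a J is shorter than the dissolving time, while in the winter flask the life of a J is longer than the dissolving time. The noon flask stays hot for 4.0 h, longer than a J lives, so you may reckon it with autumn.

The top rung holds what matters. G stands on the left of both the step that makes J.G and the steps that use J, so it divides out, and for a charge all in solution from the start, time and G merely set how far along one curve the flask has moved. That curve is governed by the selectivity factor r, the rate constant of G on J.G over the summed constants of G on J, 0.469 at 90 °C. With s, the share of J going to J.G, at 0.458, and u the fraction of the charge still J, J.G equals s over (one minus r), times u to the power r, less u.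

Its ceiling is s times r to the power r over (one minus r). In logarithms that is −0.339 plus −0.290, so −0.630, and the ceiling is 23.4 %, reached at u of 24.0 %. The curve is flat there, still 21.6 % at u of 12.0 %.

At 65 °C, r is 0.473 and s is 0.439, so the ceiling is 22.4 %. The two ceilings lie 1 percentage point apart, less than the margin, so I commit to all alike, with the hot flasks somewhat under their ceiling.

The forecast says all alike, with 21.2 % for noon, 22.1 % for winter and 21.2 % for autumn, and its ground is that “The spread is under 1.5 points”.

The simulation gives 21.0 % at noon, 22.0 % in winter and 21.0 % in autumn, so all alike, with autumn 2.4 points under its ceiling. The winter flask still holds 21.2 % of its G at 12.0 h, yet a run of 120 h leaves its J.G at 21.7 %. Now take r to the autumn flask charged with 2.7 M of G, which ends with u at 0.274 %: the curve gives 5.18 %, and that flask holds 4.49 %.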